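**Strategy.** Everything rests on forming the bond between C-2 of ring B (the resorcinol-type ring; C-2 lies between the hydroxyl-bearing and the aryloxy-bearing carbons) and the ester carbonyl carbon held by an outer oxygen of ring C (the 5-methylpyrogallol ring). A palladium-catalysed aryloxycarbonylation joins a ring A–ring B aryl iodide with a ring C–ring D bis(formate): base releases CO and phenoxide from a formate, the formyl carbon becomes the carbonyl on ring B, and the second, symmetry-equivalent formate is lost to unveil the free ring-C hydroxyl. The precursors are a benzyl-protected 2-iodo diaryl ether and a 2-aroyloxy-1,3-bis(formyloxy)arene.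

Key step: step 14

Remark on the chemistry: the target has no stereocentre and no configurationally stable axis, so it is achiral and no stereocontrol is needed.
Ring labels: A = methyl 5-hydroxy-3-methoxybenzoate ring; B = 6-hydroxy-4-methylbenzoyl ring; C = 5-methylpyrogallol ring; D = dimethyl 5-hydroxybenzene-1,3-dicarboxylate ring.

**Left fragment (rings A and B)**

Step 1
Reactants: 1 orcinol (5-methylbenzene-1,3-diol)
Product: 2 2-iodo-5-methylbenzene-1,3-diol
Conditions: I2, NaHCO3, H2O/THF, 0 °C → rt
Reagents that add atoms: iodine, II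
Why: Electrophilic aromatic iodination of the resorcinol phenoxide should go to C-2 between the two hydroxyls, as with resorcinol itself under these conditions, the 4/6 positions being further shielded by the methyl group.

Step 2
Reactants: 2 2-iodo-5-methylbenzene-1,3-diol (3 equiv); 3 2-fluoro-3-methoxybenzaldehyde
Product: 4 2-(3-hydroxy-2-iodo-5-methylphenoxy)-3-methoxybenzaldehyde
Conditions: K2CO3, DMF, 100 °C, N2
Reagents that add atoms: none
Why: Nucleophilic aromatic substitution (SNAr) of the fluoride activated by the ortho-formyl group; no transition metal is present, so the C–I bond should survive, and the excess of the symmetric diol should hold back double arylation.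

Step 3
Reactants: 4 2-(3-hydroxy-2-iodo-5-methylphenoxy)-3-methoxybenzaldehyde
Product: 6 methyl 2-(3-hydroxy-2-iodo-5-methylphenoxy)-3-methoxybenzoate, via carboxylic acid 5 (not isolated)
Conditions: NaClO2, NaH2PO4, 2-methyl-2-butene, t-BuOH/H2O, 0 °C → rt; then TMSCHN2, MeOH/toluene, 0 °C
Reagents that add atoms: sodium chlorite, [Na+].[O-]Cl=O; trimethylsilyldiazomethane, C[Si](C)(C)C=[N+]=[N-]
Why: Pinnick oxidation with an HOCl scavenger followed by diazoalkane esterification, which should methylate the carboxylic acid far faster than the phenol in the absence of base.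

Step 4
Reactants: 6 methyl 2-(3-hydroxy-2-iodo-5-methylphenoxy)-3-methoxybenzoate
Product: 8 methyl 5-hydroxy-2-(3-hydroxy-2-iodo-5-methylphenoxy)-3-methoxybenzoate, via bis-boronate 7 (not isolated)
Conditions: [Ir(OMe)(cod)]2 (cat.), dtbpy (cat.), B2pin2 (2 equiv), THF, 70 °C; then Oxone, acetone/H2O, rt
Reagents that add atoms: bis(pinacolato)diboron, CC1(C)OB(OC1(C)C)B1OC(C)(C)C(C)(C)O1; Oxone (potassium peroxymonosulfate), [K+].[O-]S(=O)(=O)OO
Why: Sterically controlled iridium-catalysed C–H borylation followed by oxidation; C-5 of ring A is the only C–H in the molecule without an ortho substituent, the phenol is masked in the flask as its O–Bpin ether, and aryl iodides are tolerated by this catalyst.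

Step 5
Reactants: 8 methyl 5-hydroxy-2-(3-hydroxy-2-iodo-5-methylphenoxy)-3-methoxybenzoate
Product: 9 methyl 5-(benzyloxy)-2-[3-(benzyloxy)-2-iodo-5-methylphenoxy]-3-methoxybenzoate
Conditions: BnBr (2.5 equiv), K2CO3, DMF, rt
Reagents that add atoms: benzyl bromide, BrCc1ccccc1
Why: Williamson ether synthesis on both phenols, giving benzyl ethers that survive the key step and fall together in the last step.

**Right fragment (rings C and D)**

Step 6
Reactants: 1 orcinol
Product: 10 1,3-bis(methoxymethoxy)-5-methylbenzene
Conditions: NaH, MOMCl, DMF, 0 °C → rt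
Reagents that add atoms: chloromethyl methyl ether, COCCl
Why: Williamson-type O-alkylation of both phenoxides, installing MOM groups that direct the metalation of step 7 and can later be removed without touching benzyl ethers.

Step 7
Reactants: 10 1,3-bis(methoxymethoxy)-5-methylbenzene
Product: 13 2,6-bis(methoxymethoxy)-4-methylphenol, via aryllithium 11 (not isolated), via dimethyl boronate 12 (not isolated)
Conditions: n-BuLi, TMEDA, THF, 0 °C; B(OMe)3, −78 °C → rt; then 30% aq. H2O2, 0 °C → rt
Reagents that add atoms: n-butyllithium, [Li]CCCC; trimethyl borate, COB(OC)OC; hydrogen peroxide, OO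
Why: Directed ortho-metalation at the carbon flanked by both OMOM groups (cooperative direction), borylation and oxidation of the C–B bond should give the central phenol of ring C.

Step 8
Reactants: 14 benzene-1,2,3-tricarboxylic acid (hemimellitic acid)
Product: 15 2,6-bis(methoxycarbonyl)benzoic acid
Conditions: MeOH, H2SO4 (cat.), reflux
Reagents that add atoms: methanol, CO
Why: Fischer esterification; by the Victor Meyer rule the central carboxyl, flanked by two ortho substituents, should resist acid-catalysed esterification while the two outer acids react.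

Step 9
Reactants: 15 2,6-bis(methoxycarbonyl)benzoic acid; 13 2,6-bis(methoxymethoxy)-4-methylphenol
Product: 17 2-[2,6-bis(methoxymethoxy)-4-methylphenyl] 1,3-dimethyl benzene-1,2,3-tricarboxylate, via acid chloride 16 (not isolated)
Conditions: (COCl)2, DMF (cat.), CH2Cl2, rt, evaporate; then 13, Et3N, DMAP (cat.), CH2Cl2, 0 → 40 °C
Reagents that add atoms: oxalyl chloride, O=C(Cl)C(Cl)=O
Why: Acid chloride formation and DMAP-catalysed acylation of the phenol; the electron-poor acid chloride should still be attacked by the acylpyridinium route although both partners are di-ortho-substituted.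

Step 10
Reactants: 17 2-[2,6-bis(methoxymethoxy)-4-methylphenyl] 1,3-dimethyl benzene-1,2,3-tricarboxylate
Product: 19 2-[2,6-bis(methoxymethoxy)-4-methylphenyl] 1,3-dimethyl 5-hydroxybenzene-1,2,3-tricarboxylate, via aryl boronate 18 (not isolated)
Conditions: [Ir(OMe)(cod)]2 (cat.), dtbpy (cat.), B2pin2, THF, 70 °C; then Oxone, acetone/H2O, rt
Reagents that add atoms: bis(pinacolato)diboron, CC1(C)OB(OC1(C)C)B1OC(C)(C)C(C)(C)O1; Oxone (potassium peroxymonosulfate), [K+].[O-]S(=O)(=O)OO
Why: Sterically controlled iridium-catalysed C–H borylation and oxidation; C-5 of ring D (meta to both methyl esters) is the only unhindered C–H, as both ring-C hydrogens lie between OMOM and methyl.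

Step 11
Reactants: 19 2-[2,6-bis(methoxymethoxy)-4-methylphenyl] 1,3-dimethyl 5-hydroxybenzene-1,2,3-tricarboxylate
Product: 20 2-[2,6-bis(methoxymethoxy)-4-methylphenyl] 1,3-dimethyl 5-(benzyloxy)benzene-1,2,3-tricarboxylate
Conditions: BnBr, K2CO3, DMF, rt
Reagents that add atoms: benzyl bromide, BrCc1ccccc1
Why: Williamson ether synthesis on the acidic ring-D phenol; the hindered aryl ester should tolerate anhydrous carbonate.

Step 12
Reactants: 20 2-[2,6-bis(methoxymethoxy)-4-methylphenyl] 1,3-dimethyl 5-(benzyloxy)benzene-1,2,3-tricarboxylate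
Product: 21 2-(2,6-dihydroxy-4-methylphenyl) 1,3-dimethyl 5-(benzyloxy)benzene-1,2,3-tricarboxylate
Conditions: conc. HCl (cat.), MeOH/THF, 40 °C
Reagents that add atoms: none
Why: Acid-catalysed acetal exchange removes both MOM groups as dimethoxymethane; methanol cannot scramble the methyl esters, the di-ortho-substituted aryl ester should resist methanolysis, and the benzyl ether is stable.

Step 13
Reactants: 21 2-(2,6-dihydroxy-4-methylphenyl) 1,3-dimethyl 5-(benzyloxy)benzene-1,2,3-tricarboxylate
Product: 22 2-[2,6-bis(formyloxy)-4-methylphenyl] 1,3-dimethyl 5-(benzyloxy)benzene-1,2,3-tricarboxylate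
Conditions: HCO2H/Ac2O (premixed, 55 °C), then 21, NaOAc (cat.), THF, 0 °C → rt; volatiles removed, used crude
Reagents that add atoms: formic acid, O=CO (delivered as acetic formic anhydride, CC(=O)OC=O)
Why: O-Formylation with the mixed anhydride, whose formyl carbonyl is the more electrophilic one; both equivalent phenols react, so no selectivity is needed.

**Union and end game**

Step 14
Reactants: 9 methyl 5-(benzyloxy)-2-[3-(benzyloxy)-2-iodo-5-methylphenoxy]-3-methoxybenzoate; 22 2-[2,6-bis(formyloxy)-4-methylphenyl] 1,3-dimethyl 5-(benzyloxy)benzene-1,2,3-tricarboxylate (2 equiv)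
Product: 23 tri-O-benzyl derivative of the target (benzyl ethers on the ring A, ring B and ring D hydroxyls; ring C hydroxyl free), via regenerated diol 21 (not isolated)
Conditions: Pd(OAc)2 (5 mol%), Xantphos (10 mol%), Et3N (3 equiv), toluene, 80 °C, sealed tube
Reagents that add atoms: none
Why: Triethylamine triggers α-elimination of a formate of 22, releasing CO and the ring-C phenoxide in the flask; Pd(0)/Xantphos adds oxidatively to the C–I bond of 9, CO inserts so that C-2 of ring B becomes bonded to the former formyl carbon, and capture of the aroyl–palladium species by the phenoxide closes the ester. The closest known reaction type is the palladium-catalysed aryloxycarbonylation of aryl halides with aryl formates as a combined CO and phenol source. No ring is closed and no stereocentre is formed. The step needs activation of the single C–I bond (no other halide is present; esters and benzyl ethers are inert to Pd(0) here), mono-acylation of the diol, and no migration of the ring-D acyl group. The two outer oxygens of ring C are equivalent by symmetry, so either gives the same product; the twofold excess of 22 and the bulk of the first aroyl group should hold back a second acylation, and the unused formate is lost as CO to leave the free hydroxyl. The di-ortho-substituted ring-D benzoate is shielded against attack by the neighbouring phenoxide, which should suppress acyl migration.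

Step 15
Reactants: 23 tri-O-benzyl derivative of the target
Product: 24 target
Conditions: H2 (1 atm), 10% Pd/C, EtOAc, rt
Reagents that add atoms: none
Why: Hydrogenolysis of the three benzyl ethers under neutral conditions in a non-nucleophilic solvent should leave the two aryl esters and three methyl esters untouched.

**Compound list**

1 | orcinol (5-methylbenzene-1,3-diol) | Cc1cc(O)cc(O)c1 | starting material
2 | 2-iodo-5-methylbenzene-1,3-diol | Cc1cc(O)c(I)c(O)c1 | intermediate
3 | 2-fluoro-3-methoxybenzaldehyde | COc1cccc(C=O)c1F | starting material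
4 | 2-(3-hydroxy-2-iodo-5-methylphenoxy)-3-methoxybenzaldehyde | COc1cccc(C=O)c1Oc1cc(C)cc(O)c1I | intermediate
5 | 2-(3-hydroxy-2-iodo-5-methylphenoxy)-3-methoxybenzoic acid (not isolated) | COc1cccc(C(=O)O)c1Oc1cc(C)cc(O)c1I | intermediate
6 | methyl 2-(3-hydroxy-2-iodo-5-methylphenoxy)-3-methoxybenzoate | COC(=O)c1cccc(OC)c1Oc1cc(C)cc(O)c1I | intermediate
7 | methyl 2-[2-iodo-5-methyl-3-(pinacolboryloxy)phenoxy]-3-methoxy-5-(pinacolboryl)benzoate (not isolated) | COC(=O)c1cc(B2OC(C)(C)C(C)(C)O2)cc(OC)c1Oc1cc(C)cc(OB2OC(C)(C)C(C)(C)O2)c1I | intermediate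
8 | methyl 5-hydroxy-2-(3-hydroxy-2-iodo-5-methylphenoxy)-3-methoxybenzoate | COC(=O)c1cc(O)cc(OC)c1Oc1cc(C)cc(O)c1I | intermediate
9 | methyl 5-(benzyloxy)-2-[3-(benzyloxy)-2-iodo-5-methylphenoxy]-3-methoxybenzoate | COC(=O)c1cc(OCc2ccccc2)cc(OC)c1Oc1cc(C)cc(OCc2ccccc2)c1I | intermediate
10 | 1,3-bis(methoxymethoxy)-5-methylbenzene | COCOc1cc(C)cc(OCOC)c1 | intermediate
11 | [2,6-bis(methoxymethoxy)-4-methylphenyl]lithium (not isolated) | COCOc1cc(C)cc(OCOC)c1[Li] | intermediate
12 | dimethyl [2,6-bis(methoxymethoxy)-4-methylphenyl]boronate (not isolated) | COCOc1cc(C)cc(OCOC)c1B(OC)OC | intermediate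
13 | 2,6-bis(methoxymethoxy)-4-methylphenol | COCOc1cc(C)cc(OCOC)c1O | intermediate
14 | benzene-1,2,3-tricarboxylic acid (hemimellitic acid) | OC(=O)c1cccc(C(=O)O)c1C(=O)O | starting material
15 | 2,6-bis(methoxycarbonyl)benzoic acid | COC(=O)c1cccc(C(=O)OC)c1C(=O)O | intermediate
16 | dimethyl 2-(chlorocarbonyl)benzene-1,3-dicarboxylate (not isolated) | COC(=O)c1cccc(C(=O)OC)c1C(=O)Cl | intermediate
17 | 2-[2,6-bis(methoxymethoxy)-4-methylphenyl] 1,3-dimethyl benzene-1,2,3-tricarboxylate | COC(=O)c1cccc(C(=O)OC)c1C(=O)Oc1c(OCOC)cc(C)cc1OCOC | intermediate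
18 | 2-[2,6-bis(methoxymethoxy)-4-methylphenyl] 1,3-dimethyl 5-(4,4,5,5-tetramethyl-1,3,2-dioxaborolan-2-yl)benzene-1,2,3-tricarboxylate (not isolated) | COC(=O)c1cc(B2OC(C)(C)C(C)(C)O2)cc(C(=O)OC)c1C(=O)Oc1c(OCOC)cc(C)cc1OCOC | intermediate
19 | 2-[2,6-bis(methoxymethoxy)-4-methylphenyl] 1,3-dimethyl 5-hydroxybenzene-1,2,3-tricarboxylate | COC(=O)c1cc(O)cc(C(=O)OC)c1C(=O)Oc1c(OCOC)cc(C)cc1OCOC | intermediate
20 | 2-[2,6-bis(methoxymethoxy)-4-methylphenyl] 1,3-dimethyl 5-(benzyloxy)benzene-1,2,3-tricarboxylate | COC(=O)c1cc(OCc2ccccc2)cc(C(=O)OC)c1C(=O)Oc1c(OCOC)cc(C)cc1OCOC | intermediate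
21 | 2-(2,6-dihydroxy-4-methylphenyl) 1,3-dimethyl 5-(benzyloxy)benzene-1,2,3-tricarboxylate | COC(=O)c1cc(OCc2ccccc2)cc(C(=O)OC)c1C(=O)Oc1c(O)cc(C)cc1O | intermediate
22 | 2-[2,6-bis(formyloxy)-4-methylphenyl] 1,3-dimethyl 5-(benzyloxy)benzene-1,2,3-tricarboxylate | COC(=O)c1cc(OCc2ccccc2)cc(C(=O)OC)c1C(=O)Oc1c(OC=O)cc(C)cc1OC=O | intermediate
23 | tri-O-benzyl derivative of the target | COC(=O)c1cc(OCc2ccccc2)cc(OC)c1Oc1cc(C)cc(OCc2ccccc2)c1C(=O)Oc1cc(C)cc(O)c1OC(=O)c1c(C(=O)OC)cc(OCc2ccccc2)cc1C(=O)OC | intermediate
24 | target | COC(=O)c1cc(O)cc(OC)c1Oc1cc(C)cc(O)c1C(=O)Oc1cc(C)cc(O)c1OC(=O)c1c(C(=O)OC)cc(O)cc1C(=O)OC | target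

**Step count and risks**

Total step count: 15. Longest linear sequence: 9 steps (steps 6, 7, 9, 10, 11, 12, 13, 14, 15, from orcinol). The left fragment takes steps 1–5; hemimellitic acid enters at step 8.

Steps most likely to fail:

1. Step 14. The hindered aroyl–palladium species may be captured slowly, so that hydrodeiodination competes; the diol may be acylated twice; or the ring-D acyl group may migrate to the neighbouring phenoxide under amine base. Fallback (classical esterification): from 9, iodine–magnesium exchange (i-PrMgCl·LiCl, THF, −40 °C, at which the methyl ester is tolerated) and a CO2 quench would give 2-(benzyloxy)-6-[4-(benzyloxy)-2-methoxy-6-(methoxycarbonyl)phenoxy]-4-methylbenzoic acid F1. Oxalyl chloride with catalytic DMF would convert it into the acid chloride F2, and acylation of an excess of diol 21 (Et3N, DMAP, CH2Cl2, 0 °C) would rejoin the route at 23.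

2. Step 9. Acyl substitution between a di-ortho-substituted acid chloride and a di-ortho-substituted phenol may be too slow, and the acid chloride may instead cyclise onto a neighbouring ester with loss of chloromethane. Fallback (bond formed at the ring carbon instead of the crowded acyl carbon): from 13, palladium-catalysed carbonylative esterification with commercial dimethyl 2-iodoisophthalate (Pd(OAc)2, Xantphos, CO 1 atm, Et3N, toluene, 90 °C) would give 17 directly, rejoining the route at 17.

3. Step 2. The ortho-iodophenoxide is hindered and weakly nucleophilic, so substitution may be slow, and the second hydroxyl may be arylated as well. Fallback (metal-free arylation with an iodonium salt): commercial methyl 2-iodo-3-methoxybenzoate would be oxidised (mCPBA, TsOH·H2O, MeCN) and trapped with 1,3,5-trimethoxybenzene to give [2-methoxy-6-(methoxycarbonyl)phenyl](2,4,6-trimethoxyphenyl)iodonium tosylate F3. From 2 (excess), deprotonation with t-BuOK and reaction with this salt in THF at rt should transfer the ester-bearing aryl group to oxygen and leave the C–I bond of 2 intact. This rejoins the route at 6 and makes step 3 unnecessary.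

**Further compounds**

F1 | step 14 | 2-(benzyloxy)-6-[4-(benzyloxy)-2-methoxy-6-(methoxycarbonyl)phenoxy]-4-methylbenzoic acid | COC(=O)c1cc(OCc2ccccc2)cc(OC)c1Oc1cc(C)cc(OCc2ccccc2)c1C(=O)O
F2 | step 14 | 2-(benzyloxy)-6-[4-(benzyloxy)-2-methoxy-6-(methoxycarbonyl)phenoxy]-4-methylbenzoyl chloride | COC(=O)c1cc(OCc2ccccc2)cc(OC)c1Oc1cc(C)cc(OCc2ccccc2)c1C(=O)Cl
F0 | step 9 | none | none
F3 | step 2 | [2-methoxy-6-(methoxycarbonyl)phenyl](2,4,6-trimethoxyphenyl)iodonium tosylate | COC(=O)c1cccc(OC)c1[I+]c1c(OC)cc(OC)cc1OC.Cc1ccc(cc1)S(=O)(=O)[O-]
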